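A small charge of substrate, 10 mM in teal against 20 mM in amber, opens the reckoning, because the question is whether opening runs as a fixed amount per minute or as a share of the charge. The flasks and the questions stand here.

| flask | substrate | reagent | free catalyst | second catalyst | temperature | remark | time |
|---|---|---|---|---|---|---|---|
| amber | 20 mM | 21 mM | 0.67 mM | 0.26 mM | 64 °C | run made earlier |  |
| green | 20 mM | 21 mM | 1.5 mM | 0.26 mM | 105 °C | run made earlier |  |
| teal | 10 mM | 21 mM | 1 mM | 0.26 mM | 64 °C | run made earlier |  |
| theta | 20 mM | 21.0 mM | 1.0 mM | 0.26 mM | 45 °C |  | 80 min |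
| beta | 20 mM | 21.0 mM | 1.0 mM | 0.26 mM | 120 °C |  | 80 min |
| alpha | 20 mM | 21.0 mM | 1.0 mM | 0.26 mM | 70 °C |  | 80 min |
| gamma | 20 mM | 21.0 mM | 1.0 mM | 0.26 mM | 95 °C |  | 80 min |

| run | time / min | open intermediate / % | product / % |
|---|---|---|---|
| amber | 1.50 | 6 | 0 |
| amber | 2.50 | 2 | 3 |
| amber | 4.00 | 0 | 1 |
| amber | 8.00 | 3 | 0 |
| amber | 12.0 | 5 | 0 |
| amber | 20.0 | 10 | 0 |
| green | 0.200 | 7 | 1 |
| green | 0.333 | 4 | 0 |
| green | 0.500 | 10 | 1 |
| green | 1.00 | 18 | 0 |
| green | 1.50 | 21 | 2 |
| green | 2.50 | 40 | 0 |
| teal | 4.00 | 5 | 0 |
| teal | 8.00 | 9 | 0 |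
| teal | 12.0 | 11 | 0 |
| teal | 15.0 | 12 | 0 |
| teal | 20.0 | 13 | 0 |

(standard deviation of a reading: 2 percentage points)

- the numbers in the tables scatter with a standard deviation of 2 percentage points

1. the flask with the highest amount of open intermediate, in percent of the substrate charged ("all alike" if they lie within 1.5 percentage points) (theta / beta / alpha / gamma / all alike)
2. final open intermediate, as a percentage of the substrate charged, in theta
3. final open intermediate, as a percentage of the substrate charged, in beta
4. final open intermediate, as a percentage of the substrate charged, in alpha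
5. final open intermediate, as a percentage of the substrate charged, in gamma

Teal reads 13% open intermediate at 20.0 min with 1 mM free catalyst, which as a first-order loss of substrate gives a constant k of 0.00696 min⁻¹. Amber has twice the substrate and reads 10% at 20.0 min; scaled to the 1.0 mM of free catalyst in the asked flasks, it gives 0.00786 min⁻¹. These two figures lie close together, so opening is taken as a share of the charge per minute, proportional to [free catalyst], and amber's figure is carried on as the value at 64 °C. Green, scaled the same way, gives 0.136 min⁻¹ at 105 °C.

A straight line in ln k against temperature through amber and green, a rough step, puts k at 0.0119 min⁻¹ for alpha, whose figure after 80 min is 61.5%. This is the ceiling, one minus exp(−kt), the share of the charge that opening has passed; open intermediate is taken to stand below it, with product formed from it. Theta's ceiling is 15.4% and gamma's 99.6%.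

For a floor, amber's last product reading is 0%, and two standard deviations of scatter over 20.0 min, kept at that pace for 80 min, allow a loss of 16 points. Alpha is therefore bracketed from 45.5% up to its ceiling; this bracket assumes the pace holds.

The forecast gave 5% for theta, 19% for alpha, 45% for gamma and 65% for beta, with beta highest. Teal's levelling, in its words, “looks like an equilibrium rather than a stoichiometric limit”. Its alpha range ends at 25%, lower than the floor reckoned here.

The flasks give 11.7% in theta, 58.0% in alpha, 84.9% in gamma and 50.4% in beta, so gamma stands highest.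

    substrate + free catalyst → free catalyst + open intermediate (k = 12.5 M⁻¹ min⁻¹, Ea = 75.0 kJ mol⁻¹)
    second catalyst + open intermediate ⇌ catalyst intermediate (K = 87.0 M⁻¹, k = 149 M⁻¹ min⁻¹, Ea = 49.0 kJ mol⁻¹, ΔH = −2.00 kJ mol⁻¹)
    reagent + catalyst intermediate → second catalyst + product (k = 27.1 M⁻¹ min⁻¹, Ea = 70.0 kJ mol⁻¹)
    2 second catalyst ⇌ resting dimer (K = 8.60 × 10⁵ M⁻¹, k = 1030 M⁻¹ min⁻¹, Ea = 49.0 kJ mol⁻¹, ΔH = −22.0 kJ mol⁻¹)
    free catalyst ⇌ dormant form (K = 0.206, k = 0.00387 min⁻¹, Ea = 118 kJ mol⁻¹, ΔH = 6.00 kJ mol⁻¹)
    (constants at 70 °C)

Open intermediate and product together reach 59.6% in alpha against its ceiling of 61.5%, and 11.8% in theta against 15.4%. In gamma, substrate has a half-life by opening of 11 min at 10.7 min, shorter than the 96 min that open intermediate has at 80.0 min by the forward step to catalyst intermediate, and gamma then holds 84.9% open intermediate beside 14.2% product. At that time open intermediate is made at 0.247 of the rate at which it is used, and gamma left until 3.0 h holds 69.5%.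

(The readings are simulated for an exercise; noise was put on by code.)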